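The methylene bridge is cut into a Mannich base of ring B and butanoyl-methylphloroglucinol (ring A); ring B is then traced to an aryne. In ring B (C1' bridge carbon, C2' OH, C3' CH3, C4' OCH3, C5' butanoyl, C6' OH) the acyl carbon C5' and the hydroxyl carbon C6' are adjacent, and C5' sits next to the methoxy carbon C4'. Insertion of a C5'–C6' aryne into the C–O bond of butyric acid therefore installs the C6'–O and C5'–acyl bonds in one operation, the methoxy group dictating the orientation. The precursor is an ortho-silylaryl triflate with the triflate at C5', silicon at C6' and a benzyl ether on the C2' oxygen.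

Key step: step 6

Remark: the target has no stereocentre, so no step has to set or preserve configuration; primed locants always refer to ring B as defined above.

Step 1
Reactants: 1 2,4-dihydroxy-3-methylbenzaldehyde
Product: 2 4-(benzyloxy)-2-hydroxy-3-methylbenzaldehyde
Conditions: BnBr (1.05 equiv), NaHCO3, KI (cat.), MeCN, 80 °C
Reagents that add atoms: benzyl bromide, BrCc1ccccc1
Why: Williamson etherification in which the 2-hydroxyl is held in a hydrogen bond to the formyl oxygen and shielded by the methyl group, so the weak base should ionise and benzylate only the 4-hydroxyl.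

Step 2
Reactants: 2 4-(benzyloxy)-2-hydroxy-3-methylbenzaldehyde
Product: 3 4-(benzyloxy)-2-methoxy-3-methylbenzaldehyde
Conditions: MeI, K2CO3, DMF, 40 °C
Reagents that add atoms: iodomethane, CI
Why: Williamson O-methylation with carbonate in a dipolar aprotic solvent, which opens the chelate; the 2-hydroxyl is the only nucleophilic site left.

Step 3
Reactants: 3 4-(benzyloxy)-2-methoxy-3-methylbenzaldehyde
Product: 5 4-(benzyloxy)-2-methoxy-3-methylphenol, via 4-(benzyloxy)-2-methoxy-3-methylphenyl formate 4 (not isolated)
Conditions: mCPBA, CH2Cl2, 0 °C → rt; aq. NaHCO3/Na2S2O3 wash; then K2CO3 (cat.), MeOH, rt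
Reagents that add atoms: 3-chloroperoxybenzoic acid, OOC(=O)c1cccc(Cl)c1
Why: Baeyer–Villiger (Dakin-type) oxidation of an electron-rich benzaldehyde, in which the aryl group with ortho- and para-alkoxy donors migrates in preference to hydride; base-catalysed methanolysis of the formate then frees the phenol and leaves both ethers intact.

Step 4
Reactants: 5 4-(benzyloxy)-2-methoxy-3-methylphenol
Product: 6 4-(benzyloxy)-6-bromo-2-methoxy-3-methylphenol
Conditions: NBS (1.0 equiv), i-Pr2NH (10 mol%), CH2Cl2, 0 °C
Reagents that add atoms: N-bromosuccinimide, O=C1CCC(=O)N1Br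
Why: Amine-mediated ortho-bromination of a phenol, in which the N-bromoamine formed in situ is hydrogen-bonded to the phenol and should deliver bromine to C6, the only free ortho carbon; the para position is blocked and C5 is activated only by ether oxygens.

Step 5
Reactants: 6 4-(benzyloxy)-6-bromo-2-methoxy-3-methylphenol
Product: 9 4-(benzyloxy)-2-methoxy-3-methyl-6-(trimethylsilyl)phenyl trifluoromethanesulfonate, via [4-(benzyloxy)-6-bromo-2-methoxy-3-methylphenoxy]trimethylsilane 7 (not isolated), via lithium 4-(benzyloxy)-2-methoxy-3-methyl-6-(trimethylsilyl)phenolate 8 (not isolated)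
Conditions: HMDS, THF, 70 °C, then evaporation; n-BuLi, THF, −78 °C; Tf2O, −78 °C → rt
Reagents that add atoms: hexamethyldisilazane, C[Si](C)(C)N[Si](C)(C)C; trifluoromethanesulfonic anhydride, O=S(=O)(OS(=O)(=O)C(F)(F)F)C(F)(F)F
Why: O-silylation, bromine–lithium exchange and 1,3-migration of silicon from oxygen to carbon (retro-Brook rearrangement) should give the lithium ortho-silylphenoxide, which Tf2O traps on oxygen; this is the standard preparation of ortho-silylaryl triflates and tolerates benzyl and methyl ethers at −78 °C.

Step 6
Reactants: 9 4-(benzyloxy)-2-methoxy-3-methyl-6-(trimethylsilyl)phenyl trifluoromethanesulfonate; 10 butyric acid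
Product: 13 1-[4-(benzyloxy)-6-hydroxy-2-methoxy-3-methylphenyl]butan-1-one, via cesium butanoate 11 (not isolated), via 5-(benzyloxy)-3-methoxy-4-methylbenzyne 12 (not isolated)
Conditions: butyric acid (1.3 equiv), CsF (4 equiv, dried), THF, 125 °C, sealed tube; aq. NH4Cl work-up
Reagents that add atoms: none
Why: Fluoride attacks silicon in 9 and triflate leaves from the neighbouring carbon to give aryne 12 (C5'≡C6'); butanoate 11 adds through oxygen to C6', the aryne carbon remote from the C4' methoxy group, so that the aryl anion develops at C5', where the adjacent C–O bond stabilises it inductively. The anion then attacks the carbonyl of the aryl ester just formed through a four-membered transition state, and the acyl group moves from oxygen to C5', the chelated ortho-acyl phenoxide being the thermodynamic sink. This is the known insertion of arynes into the C–O bond of carboxylic acids, an aryne 1,2-oxyacylation related to an anionic Fries shift. No ring is closed and no stereocentre is formed. The step needs regioselective addition to an unsymmetrical aryne and an acyl shift that is faster than protonation of the aryl anion. The first is secured by the methoxy group beside the triple bond and by the unhindered C6' next to the unsubstituted C1'; the second by the high temperature, the aprotic medium and only a small excess of acid.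

Step 7
Reactants: 13 1-[4-(benzyloxy)-6-hydroxy-2-methoxy-3-methylphenyl]butan-1-one
Product: 14 1-(4,6-dihydroxy-2-methoxy-3-methylphenyl)butan-1-one
Conditions: H2 (1 atm), 10% Pd/C, EtOAc, rt
Reagents that add atoms: none
Why: Catalytic hydrogenolysis of a benzyl aryl ether; at ambient pressure and temperature the hydrogen-bonded aryl ketone and the methyl ether should not be reduced.

Step 8
Reactants: 14 1-(4,6-dihydroxy-2-methoxy-3-methylphenyl)butan-1-one
Product: 15 1-{3-[(dimethylamino)methyl]-2,4-dihydroxy-6-methoxy-5-methylphenyl}butan-1-one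
Conditions: Me2NH (40% aq., 1.5 equiv) premixed with HCHO (37% aq., 1.05 equiv), EtOH, 0 °C → rt
Reagents that add atoms: formaldehyde, C=O; dimethylamine, CNC
Why: Phenolic Mannich reaction in which the iminium ion attacks the single unsubstituted ring carbon, which lies between the two hydroxyls; premixing formaldehyde with excess amine should suppress formation of a bis-aryl methane.

Step 9
Reactants: 16 2-methylphloroglucinol (2-methylbenzene-1,3,5-triol)
Product: 17 1-(2,4,6-trihydroxy-3-methylphenyl)butan-1-one
Conditions: butanoyl chloride (1.05 equiv), AlCl3 (3.5 equiv), PhNO2/CH2Cl2, 0 → 50 °C; ice/aq. HCl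
Reagents that add atoms: butanoyl chloride, CCCC(=O)Cl
Why: Friedel–Crafts C-acylation of a phloroglucinol at one of its two equivalent free carbons; the first acyl group deactivates the ring, so monoacylation is expected.

Step 10
Reactants: 15 1-{3-[(dimethylamino)methyl]-2,4-dihydroxy-6-methoxy-5-methylphenyl}butan-1-one; 17 1-(2,4,6-trihydroxy-3-methylphenyl)butan-1-one (1.2 equiv)
Product: 18 1-[3-[(3-butanoyl-2,6-dihydroxy-4-methoxy-5-methylphenyl)methyl]-2,4,6-trihydroxy-5-methylphenyl]butan-1-one (target)
Conditions: 1,4-dioxane, 100 °C, slow N2 stream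
Reagents that add atoms: none
Why: Thermal loss of dimethylamine from the ortho-hydroxybenzylamine should give an ortho-quinone methide, which C5 of 17, its only free ring carbon, captures in a conjugate addition (Friedel–Crafts-type alkylation); tautomerisation then restores both aromatic rings.

Compound list
1 | 2,4-dihydroxy-3-methylbenzaldehyde | O=Cc1ccc(O)c(C)c1O | starting material
2 | 4-(benzyloxy)-2-hydroxy-3-methylbenzaldehyde | O=Cc1ccc(OCc2ccccc2)c(C)c1O | intermediate
3 | 4-(benzyloxy)-2-methoxy-3-methylbenzaldehyde | COc1c(C=O)ccc(OCc2ccccc2)c1C | intermediate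
4 | 4-(benzyloxy)-2-methoxy-3-methylphenyl formate | COc1c(OC=O)ccc(OCc2ccccc2)c1C | intermediate
5 | 4-(benzyloxy)-2-methoxy-3-methylphenol | COc1c(O)ccc(OCc2ccccc2)c1C | intermediate
6 | 4-(benzyloxy)-6-bromo-2-methoxy-3-methylphenol | COc1c(C)c(OCc2ccccc2)cc(Br)c1O | intermediate
7 | [4-(benzyloxy)-6-bromo-2-methoxy-3-methylphenoxy]trimethylsilane | COc1c(C)c(OCc2ccccc2)cc(Br)c1O[Si](C)(C)C | intermediate
8 | lithium 4-(benzyloxy)-2-methoxy-3-methyl-6-(trimethylsilyl)phenolate | COc1c(C)c(OCc2ccccc2)cc([Si](C)(C)C)c1[O-].[Li+] | intermediate
9 | 4-(benzyloxy)-2-methoxy-3-methyl-6-(trimethylsilyl)phenyl trifluoromethanesulfonate | COc1c(C)c(OCc2ccccc2)cc([Si](C)(C)C)c1OS(=O)(=O)C(F)(F)F | intermediate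
10 | butyric acid | CCCC(=O)O | starting material
11 | cesium butanoate | CCCC(=O)[O-].[Cs+] | intermediate
12 | 5-(benzyloxy)-3-methoxy-4-methylbenzyne | COC1=C(C)C(OCc2ccccc2)=CC#C1 | intermediate
13 | 1-[4-(benzyloxy)-6-hydroxy-2-methoxy-3-methylphenyl]butan-1-one | CCCC(=O)c1c(O)cc(OCc2ccccc2)c(C)c1OC | intermediate
14 | 1-(4,6-dihydroxy-2-methoxy-3-methylphenyl)butan-1-one | CCCC(=O)c1c(O)cc(O)c(C)c1OC | intermediate
15 | 1-{3-[(dimethylamino)methyl]-2,4-dihydroxy-6-methoxy-5-methylphenyl}butan-1-one | CCCC(=O)c1c(O)c(CN(C)C)c(O)c(C)c1OC | intermediate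
16 | 2-methylphloroglucinol | Cc1c(O)cc(O)cc1O | starting material
17 | 1-(2,4,6-trihydroxy-3-methylphenyl)butan-1-one | CCCC(=O)c1c(O)cc(O)c(C)c1O | intermediate
18 | 1-[3-[(3-butanoyl-2,6-dihydroxy-4-methoxy-5-methylphenyl)methyl]-2,4,6-trihydroxy-5-methylphenyl]butan-1-one | CCCC(=O)c1c(O)c(C)c(O)c(Cc2c(O)c(C)c(OC)c(C(=O)CCC)c2O)c1O | target

Total step count: 10. Longest linear sequence: 9 (steps 1–8 and 10); step 9 is a one-step branch.

Steps most likely to fail

Step 6. Protonation of the C5' aryl anion by hydrogen fluoride, bifluoride or traces of water may outrun the oxygen-to-carbon acyl shift, so that the sequence stops at the aryl ester; the product phenoxide may also add to a second aryne. The fallback avoids the aryne and sets out from 17. Two equivalents of MOMCl with i-Pr2NEt in CH2Cl2 should protect the 4- and 6-hydroxyls and leave the hydroxyl at C2, which is chelated to the ketone and hemmed in by the methyl group, giving 1-[2-hydroxy-4,6-bis(methoxymethoxy)-3-methylphenyl]butan-1-one F1. MeI and K2CO3 in DMF at 60 °C should then methylate this last hydroxyl to 1-[2-methoxy-4,6-bis(methoxymethoxy)-3-methylphenyl]butan-1-one F2. HCl in MeOH should remove both acetals and bring the route back at 14.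

Step 10. Thermal expulsion of dimethylamine may be slow, and at the temperature needed the product may re-form an ortho-quinone methide, so that the bridge is exchanged between rings and symmetrical dimers arise. The fallback replaces thermal activation by a charged leaving group and sets out from 15. MeI in acetone at rt should quaternise the amine to 1-(3-butanoyl-2,6-dihydroxy-4-methoxy-5-methylphenyl)-N,N,N-trimethylmethanaminium iodide F3. Treating F3 with the sodium salt of 17 (NaH, THF/DMF, 0 °C → rt) should release trimethylamine and C-alkylate 17 without heating, returning to the route at 18.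

Step 4. Bromination may stray to C5 under the influence of the two ether oxygens, or the hydroquinone monoether may be oxidised to a quinone. The fallback installs silicon by directed ortho-metalation and sets out from 5. i-PrNCO with catalytic Et3N in CH2Cl2 should give 4-(benzyloxy)-2-methoxy-3-methylphenyl N-(propan-2-yl)carbamate F4. N-Silylation in situ (TMSOTf, TMEDA, Et2O, 0 °C), lithiation at the only ortho C–H (n-BuLi, TMEDA, −78 °C) and a TMSCl quench should give 4-(benzyloxy)-2-methoxy-3-methyl-6-(trimethylsilyl)phenyl N-(propan-2-yl)carbamate F5. Et2NH and DBU in MeCN at 40 °C should cleave the carbamate to 4-(benzyloxy)-2-methoxy-3-methyl-6-(trimethylsilyl)phenol F6, and PhNTf2 added to the same flask should give 9, where the route resumes.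

Further compounds
F1 | step 6 | 1-[2-hydroxy-4,6-bis(methoxymethoxy)-3-methylphenyl]butan-1-one | CCCC(=O)c1c(O)c(C)c(OCOC)cc1OCOC
F2 | step 6 | 1-[2-methoxy-4,6-bis(methoxymethoxy)-3-methylphenyl]butan-1-one | CCCC(=O)c1c(OC)c(C)c(OCOC)cc1OCOC
F3 | step 10 | 1-(3-butanoyl-2,6-dihydroxy-4-methoxy-5-methylphenyl)-N,N,N-trimethylmethanaminium iodide | CCCC(=O)c1c(O)c(C[N+](C)(C)C)c(O)c(C)c1OC.[I-]
F4 | step 4 | 4-(benzyloxy)-2-methoxy-3-methylphenyl N-(propan-2-yl)carbamate | COc1c(C)c(OCc2ccccc2)ccc1OC(=O)NC(C)C
F5 | step 4 | 4-(benzyloxy)-2-methoxy-3-methyl-6-(trimethylsilyl)phenyl N-(propan-2-yl)carbamate | COc1c(C)c(OCc2ccccc2)cc([Si](C)(C)C)c1OC(=O)NC(C)C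
F6 | step 4 | 4-(benzyloxy)-2-methoxy-3-methyl-6-(trimethylsilyl)phenol | COc1c(C)c(OCc2ccccc2)cc([Si](C)(C)C)c1O
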